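**Plan**

- Tetralin numbering: C1 carries the pendant aryl group, C2 and C3 carry the CH2O carbons C2a and C3a, C4 is the ring CH2, and C4a–C8a belong to ring A. Ring B is C1–C4 plus C4a and C8a.
- Retrosynthetic cuts, in order: the O–S bond at C2a and the two benzyl ethers; then C2–C3 and C4–C4a of ring B in one operation; then the C1–aryl bond; then the lactone and C=C bonds of a coumarin-3-carboxylate built from a ring A salicylaldehyde and dimethyl malonate.
- Enabling feature: C4, C3 and C3a are three consecutive carbons of buta-1,3-diene, lying between aryl carbon C4a of ring A and C2, the carbon that carries C2a. The fourth diene carbon is cut off later.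
- Forward order: ring A is dressed as a salicylaldehyde. A temporary coumarin ring takes up the pendant aryl group at C1 and is opened to a malonate and a phenol, which becomes the C4a triflate. Ring B then closes onto butadiene, one ester becomes C2a–OSO3H and the vinyl group becomes C3a–OH.
- Stereochemistry: C1 from rhodium/(R)-Segphos conjugate arylation; C3 from the ring closure, steered by C1 and a matched chiral bisphosphine; C2 from thermodynamic equilibration of the ester, trans to both neighbours.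

Key step: step 10

Remark: the sulfate monoesters of the last three steps are drawn as free hydrogen sulfates, like the target; they would be handled as sodium salts, and the final product released on an acidic ion-exchange resin.
Remark: BINAP in step 10 is used in the hand matched to the (R) centre at C1; this pairing has to be assigned by a test with both antipodes.

**Route**

Step 1
Reactants: 1 syringaldehyde
Product: 2 4-(benzyloxy)-3,5-dimethoxybenzaldehyde
Conditions: BnBr, K2CO3, DMF, 60 °C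
Reagents that add atoms: benzyl bromide, BrCc1ccccc1
Why: Williamson ether synthesis on the acidic, hindered phenol; the benzyl ether withstands every later step and leaves by hydrogenolysis at the end.

Step 2
Reactants: 2 4-(benzyloxy)-3,5-dimethoxybenzaldehyde
Product: 4 4-(benzyloxy)-3,5-dimethoxyphenol, via aryl formate 3 (not isolated)
Conditions: mCPBA, CH2Cl2, 0 °C to rt; then K2CO3 (cat.), MeOH, rt
Reagents that add atoms: mCPBA, OOC(=O)c1cccc(Cl)c1
Why: Baeyer–Villiger oxidation of an electron-rich benzaldehyde (Dakin type), in which the alkoxy-substituted aryl group migrates in preference to hydride, followed by methanolysis of the formate.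

Step 3
Reactants: 4 4-(benzyloxy)-3,5-dimethoxyphenol
Product: 5 3-(benzyloxy)-6-hydroxy-2,4-dimethoxybenzaldehyde
Conditions: MgCl2, Et3N, (CH2O)n, MeCN, 80 °C
Reagents that add atoms: paraformaldehyde (formaldehyde unit), C=O
Why: Casnati–Skattebøl ortho-formylation through the magnesium phenoxide, with a second formaldehyde oxidising the benzylic alkoxide; the two ortho positions are equivalent and the para position is blocked, so a single aldehyde is expected.

Step 4
Reactants: 5 3-(benzyloxy)-6-hydroxy-2,4-dimethoxybenzaldehyde; 6 dimethyl malonate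
Product: 8 methyl 6-(benzyloxy)-5,7-dimethoxy-2-oxo-2H-chromene-3-carboxylate, via arylidene malonate 7 (not isolated)
Conditions: piperidine (cat.), AcOH (cat.), MeOH, reflux
Reagents that add atoms: none
Why: Knoevenagel condensation followed by lactonisation of the phenol onto the cis ester, the standard entry to coumarin-3-carboxylates.

Step 5
Reactants: 9 4-bromo-2,6-dimethoxyphenol
Product: 10 2-(benzyloxy)-5-bromo-1,3-dimethoxybenzene
Conditions: BnBr, K2CO3, DMF, 60 °C
Reagents that add atoms: benzyl bromide, BrCc1ccccc1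
Why: Williamson ether synthesis, as in step 1.

Step 6
Reactants: 10 2-(benzyloxy)-5-bromo-1,3-dimethoxybenzene
Product: 13 [4-(benzyloxy)-3,5-dimethoxyphenyl]boronic acid, via aryllithium 11 (not isolated), via lithium triisopropoxyborate 12 (not isolated)
Conditions: n-BuLi, THF, −78 °C; B(OiPr)3, −78 °C to rt; aq. HCl
Reagents that add atoms: triisopropyl borate, CC(C)OB(OC(C)C)OC(C)C; water, O
Why: bromine–lithium exchange at low temperature, borylation of the aryllithium and acidic hydrolysis; the exchange is much faster than ortho-lithiation next to the ethers.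

Step 7
Reactants: 8 methyl 6-(benzyloxy)-5,7-dimethoxy-2-oxo-2H-chromene-3-carboxylate; 13 [4-(benzyloxy)-3,5-dimethoxyphenyl]boronic acid
Product: 14 methyl (4R)-6-(benzyloxy)-4-[4-(benzyloxy)-3,5-dimethoxyphenyl]-5,7-dimethoxy-2-oxochromane-3-carboxylate (C3 epimers)
Conditions: Rh(acac)(C2H4)2 (3 mol %), (R)-Segphos (3.3 mol %), 13 (3 equiv), dioxane/H2O 10:1, 60 °C
Reagents that add atoms: none
Why: Hayashi–Miyaura rhodium-catalysed asymmetric 1,4-addition, in which the aryl group passes from boron to rhodium and adds to C4 of the doubly activated coumarin on the face that the (R)-bisphosphine selects for the parent coumarin, which should set the (R) centre that becomes C1, after which water protonates the rhodium enolate; the C3 centre forms as an epimer mixture and disappears in step 8.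

Step 8
Reactants: 14 methyl (4R)-6-(benzyloxy)-4-[4-(benzyloxy)-3,5-dimethoxyphenyl]-5,7-dimethoxy-2-oxochromane-3-carboxylate
Product: 15 dimethyl 2-[(R)-[3-(benzyloxy)-6-hydroxy-2,4-dimethoxyphenyl][4-(benzyloxy)-3,5-dimethoxyphenyl]methyl]propanedioate
Conditions: K2CO3 (0.2 equiv), MeOH/THF, 0 °C; AcOH quench; used at once
Reagents that add atoms: methanol, CO
Why: base-catalysed transesterification of the aryl ester (lactone methanolysis) completes the malonate and frees the phenol; cold, weakly basic conditions should avoid retro-Michael loss of malonate through an ortho-quinone methide, so C1 is not at risk.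

Step 9
Reactants: 15 dimethyl 2-[(R)-[3-(benzyloxy)-6-hydroxy-2,4-dimethoxyphenyl][4-(benzyloxy)-3,5-dimethoxyphenyl]methyl]propanedioate
Product: 16 dimethyl 2-[(R)-[3-(benzyloxy)-2,4-dimethoxy-6-(trifluoromethanesulfonyloxy)phenyl][4-(benzyloxy)-3,5-dimethoxyphenyl]methyl]propanedioate
Conditions: Tf2O, pyridine, CH2Cl2, 0 °C
Reagents that add atoms: triflic anhydride, O=S(=O)(OS(=O)(=O)C(F)(F)F)C(F)(F)F
Why: O-sulfonylation of the phenol; pyridine does not deprotonate the malonate, and the triflate both blocks relactonisation and arms C4a for oxidative addition.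

Step 10
Reactants: 16 dimethyl 2-[(R)-[3-(benzyloxy)-2,4-dimethoxy-6-(trifluoromethanesulfonyloxy)phenyl][4-(benzyloxy)-3,5-dimethoxyphenyl]methyl]propanedioate; 17 buta-1,3-diene
Product: 18 dimethyl (1R,3R)-7-(benzyloxy)-1-[4-(benzyloxy)-3,5-dimethoxyphenyl]-3-ethenyl-6,8-dimethoxy-3,4-dihydronaphthalene-2,2(1H)-dicarboxylate
Conditions: Pd(OAc)2 (5 mol %), BINAP (7.5 mol %, the matched enantiomer), K2CO3 (2 equiv), buta-1,3-diene (5 equiv), DMF, sealed tube, 80 °C
Reagents that add atoms: none
Why: Zerovalent palladium inserts into the C4a–OTf bond, the cationic arylpalladium species adds syn to a terminal double bond of butadiene (C4a–C4), and the potassium malonate attacks the inner carbon of the resulting allylpalladium unit anti to the metal (C2–C3), which returns zerovalent palladium. The closest known reaction type is the Larock carboannulation of 1,3-dienes by ortho-halo aryl malonates, run here in the cationic manifold of an aryl triflate as in Heck/allyl-capture cascades. Ring B closes in a 6-exo mode, since attack at the allyl terminus would need an eight-membered ring. The new C3 centre is controlled by C1: the C1–H bond should eclipse the planar malonate carbanion (allylic 1,3-strain), so the C1 aryl group and the allyl residue both take pseudo-equatorial sites in a chair-like transition state, giving the 1,3-cis product, and the bisphosphine, bound to an allyl unit whose faces interconvert (π–σ–π), is used in its matched hand to reinforce this. The step needs arylation at a diene terminus and capture of the allyl unit faster than β-hydride loss; the triflate with a single ortho substituent, the soft stabilised nucleophile held three bonds from C4a and an excess of diene should secure both.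

Step 11
Reactants: 18 dimethyl (1R,3R)-7-(benzyloxy)-1-[4-(benzyloxy)-3,5-dimethoxyphenyl]-3-ethenyl-6,8-dimethoxy-3,4-dihydronaphthalene-2,2(1H)-dicarboxylate
Product: 20 methyl (1R,2R,3R)-7-(benzyloxy)-1-[4-(benzyloxy)-3,5-dimethoxyphenyl]-3-ethenyl-6,8-dimethoxy-1,2,3,4-tetrahydronaphthalene-2-carboxylate, via C2-epimeric monoester 19 (not isolated)
Conditions: LiCl, H2O, DMSO, 150 °C; then NaOMe, MeOH, 65 °C
Reagents that add atoms: none
Why: Krapcho dealkoxycarbonylation (chloride removes one ester methyl group by SN2 attack and the carboxylate loses CO2) gives the monoester as a C2 epimer mixture, and methoxide equilibration through the ester enolate should settle the ester trans to both the C1 aryl and the C3 vinyl group, any residual epimer being returned to the equilibration; C1 and C3 carry no acidic hydrogen.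

Step 12
Reactants: 20 methyl (1R,2R,3R)-7-(benzyloxy)-1-[4-(benzyloxy)-3,5-dimethoxyphenyl]-3-ethenyl-6,8-dimethoxy-1,2,3,4-tetrahydronaphthalene-2-carboxylate
Product: 21 [(1R,2R,3R)-7-(benzyloxy)-1-[4-(benzyloxy)-3,5-dimethoxyphenyl]-3-ethenyl-6,8-dimethoxy-1,2,3,4-tetrahydronaphthalen-2-yl]methanol
Conditions: LiAlH4, THF, 0 °C
Reagents that add atoms: none
Why: hydride reduction of the ester to the primary alcohol C2a–OH; the vinyl group and the benzyl ethers are inert, and because C3a is still a vinyl group no hydroxyl can lactonise onto the ester.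

Step 13
Reactants: 21 [(1R,2R,3R)-7-(benzyloxy)-1-[4-(benzyloxy)-3,5-dimethoxyphenyl]-3-ethenyl-6,8-dimethoxy-1,2,3,4-tetrahydronaphthalen-2-yl]methanol
Product: 22 [(1R,2R,3R)-7-(benzyloxy)-1-[4-(benzyloxy)-3,5-dimethoxyphenyl]-3-ethenyl-6,8-dimethoxy-1,2,3,4-tetrahydronaphthalen-2-yl]methyl hydrogen sulfate
Conditions: SO3·pyridine, pyridine, rt; NaHCO3 work-up (sodium salt)
Reagents that add atoms: sulfur trioxide pyridine complex, [O-]S(=O)(=O)[n+]1ccccc1
Why: O-sulfation of the only free hydroxyl group; C3a is still masked as the vinyl group, which makes the sulfation site-selective.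

Step 14
Reactants: 22 [(1R,2R,3R)-7-(benzyloxy)-1-[4-(benzyloxy)-3,5-dimethoxyphenyl]-3-ethenyl-6,8-dimethoxy-1,2,3,4-tetrahydronaphthalen-2-yl]methyl hydrogen sulfate
Product: 25 [(1R,2S,3S)-7-(benzyloxy)-1-[4-(benzyloxy)-3,5-dimethoxyphenyl]-3-(hydroxymethyl)-6,8-dimethoxy-1,2,3,4-tetrahydronaphthalen-2-yl]methyl hydrogen sulfate, via glycol 23 (not isolated), via aldehyde 24 (not isolated)
Conditions: OsO4 (2 mol %), NaIO4, 2,6-lutidine, dioxane/H2O 3:1, rt; filter; then NaBH4, MeOH, 0 °C
Reagents that add atoms: osmium tetroxide, O=[Os](=O)(=O)=O; sodium periodate, [Na+].[O-]I(=O)(=O)=O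
Why: Lemieux–Johnson oxidation (osmium-catalysed dihydroxylation and periodate glycol cleavage) of the only alkene, then borohydride reduction, gives C3a–OH; lutidine keeps the medium near neutral so the aldehyde should not epimerise at C3, and this oxidant spares the electron-rich arenes and the sulfate (the change of descriptors is formal).

Step 15
Reactants: 25 [(1R,2S,3S)-7-(benzyloxy)-1-[4-(benzyloxy)-3,5-dimethoxyphenyl]-3-(hydroxymethyl)-6,8-dimethoxy-1,2,3,4-tetrahydronaphthalen-2-yl]methyl hydrogen sulfate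
Product: 26 [(1R,2S,3S)-7-hydroxy-1-(4-hydroxy-3,5-dimethoxyphenyl)-3-(hydroxymethyl)-6,8-dimethoxy-1,2,3,4-tetrahydronaphthalen-2-yl]methyl hydrogen sulfate (target)
Conditions: H2 (1 atm), Pd/C, MeOH, rt; then acidic ion-exchange resin
Reagents that add atoms: none
Why: hydrogenolysis of the two aryl benzyl ethers over palladium on carbon; the alkyl sulfate, the aryl methyl ethers and the three stereocentres are inert.

**Compound list**

1 | syringaldehyde | COc1cc(C=O)cc(OC)c1O | starting material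
2 | 4-(benzyloxy)-3,5-dimethoxybenzaldehyde | COc1cc(C=O)cc(OC)c1OCc1ccccc1 | intermediate
3 | 4-(benzyloxy)-3,5-dimethoxyphenyl formate | COc1cc(OC=O)cc(OC)c1OCc1ccccc1 | intermediate
4 | 4-(benzyloxy)-3,5-dimethoxyphenol | COc1cc(O)cc(OC)c1OCc1ccccc1 | intermediate
5 | 3-(benzyloxy)-6-hydroxy-2,4-dimethoxybenzaldehyde | COc1cc(O)c(C=O)c(OC)c1OCc1ccccc1 | intermediate
6 | dimethyl malonate | COC(=O)CC(=O)OC | starting material
7 | dimethyl 2-[[3-(benzyloxy)-6-hydroxy-2,4-dimethoxyphenyl]methylidene]propanedioate | COC(=O)C(=Cc1c(O)cc(OC)c(OCc2ccccc2)c1OC)C(=O)OC | intermediate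
8 | methyl 6-(benzyloxy)-5,7-dimethoxy-2-oxo-2H-chromene-3-carboxylate | COC(=O)C1=Cc2c(OC)c(OCc3ccccc3)c(OC)cc2OC1=O | intermediate
9 | 4-bromo-2,6-dimethoxyphenol | COc1cc(Br)cc(OC)c1O | starting material
10 | 2-(benzyloxy)-5-bromo-1,3-dimethoxybenzene | COc1cc(Br)cc(OC)c1OCc1ccccc1 | intermediate
11 | [4-(benzyloxy)-3,5-dimethoxyphenyl]lithium | [Li]c1cc(OC)c(OCc2ccccc2)c(OC)c1 | intermediate
12 | lithium [4-(benzyloxy)-3,5-dimethoxyphenyl]tri(propan-2-yloxy)borate | [Li+].CC(C)O[B-](OC(C)C)(OC(C)C)c1cc(OC)c(OCc2ccccc2)c(OC)c1 | intermediate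
13 | [4-(benzyloxy)-3,5-dimethoxyphenyl]boronic acid | COc1cc(B(O)O)cc(OC)c1OCc1ccccc1 | intermediate
14 | methyl (4R)-6-(benzyloxy)-4-[4-(benzyloxy)-3,5-dimethoxyphenyl]-5,7-dimethoxy-2-oxochromane-3-carboxylate, C3 epimers | COc1cc([C@@H]2c3c(OC)c(OCc4ccccc4)c(OC)cc3OC(=O)C2C(=O)OC)cc(OC)c1OCc1ccccc1 | intermediate
15 | dimethyl 2-[(R)-[3-(benzyloxy)-6-hydroxy-2,4-dimethoxyphenyl][4-(benzyloxy)-3,5-dimethoxyphenyl]methyl]propanedioate | COc1cc([C@@H](C(C(=O)OC)C(=O)OC)c2c(OC)c(OCc3ccccc3)c(OC)cc2O)cc(OC)c1OCc1ccccc1 | intermediate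
16 | dimethyl 2-[(R)-[3-(benzyloxy)-2,4-dimethoxy-6-(trifluoromethanesulfonyloxy)phenyl][4-(benzyloxy)-3,5-dimethoxyphenyl]methyl]propanedioate | COc1cc([C@@H](C(C(=O)OC)C(=O)OC)c2c(OC)c(OCc3ccccc3)c(OC)cc2OS(=O)(=O)C(F)(F)F)cc(OC)c1OCc1ccccc1 | intermediate
17 | buta-1,3-diene | C=CC=C | starting material
18 | dimethyl (1R,3R)-7-(benzyloxy)-1-[4-(benzyloxy)-3,5-dimethoxyphenyl]-3-ethenyl-6,8-dimethoxy-3,4-dihydronaphthalene-2,2(1H)-dicarboxylate | COc1cc([C@@H]2c3c(cc(OC)c(OCc4ccccc4)c3OC)C[C@H](C=C)C2(C(=O)OC)C(=O)OC)cc(OC)c1OCc1ccccc1 | intermediate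
19 | methyl (1R,3R)-7-(benzyloxy)-1-[4-(benzyloxy)-3,5-dimethoxyphenyl]-3-ethenyl-6,8-dimethoxy-1,2,3,4-tetrahydronaphthalene-2-carboxylate, mixture of C2 epimers | COc1cc([C@@H]2c3c(cc(OC)c(OCc4ccccc4)c3OC)C[C@H](C=C)C2C(=O)OC)cc(OC)c1OCc1ccccc1 | intermediate
20 | methyl (1R,2R,3R)-7-(benzyloxy)-1-[4-(benzyloxy)-3,5-dimethoxyphenyl]-3-ethenyl-6,8-dimethoxy-1,2,3,4-tetrahydronaphthalene-2-carboxylate | COc1cc([C@@H]2c3c(cc(OC)c(OCc4ccccc4)c3OC)C[C@H](C=C)[C@H]2C(=O)OC)cc(OC)c1OCc1ccccc1 | intermediate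
21 | [(1R,2R,3R)-7-(benzyloxy)-1-[4-(benzyloxy)-3,5-dimethoxyphenyl]-3-ethenyl-6,8-dimethoxy-1,2,3,4-tetrahydronaphthalen-2-yl]methanol | COc1cc([C@@H]2c3c(cc(OC)c(OCc4ccccc4)c3OC)C[C@H](C=C)[C@H]2CO)cc(OC)c1OCc1ccccc1 | intermediate
22 | [(1R,2R,3R)-7-(benzyloxy)-1-[4-(benzyloxy)-3,5-dimethoxyphenyl]-3-ethenyl-6,8-dimethoxy-1,2,3,4-tetrahydronaphthalen-2-yl]methyl hydrogen sulfate | COc1cc([C@@H]2c3c(cc(OC)c(OCc4ccccc4)c3OC)C[C@H](C=C)[C@H]2COS(=O)(=O)O)cc(OC)c1OCc1ccccc1 | intermediate
23 | [(1R,2S,3S)-7-(benzyloxy)-1-[4-(benzyloxy)-3,5-dimethoxyphenyl]-3-(1,2-dihydroxyethyl)-6,8-dimethoxy-1,2,3,4-tetrahydronaphthalen-2-yl]methyl hydrogen sulfate, carbinol epimers | COc1cc([C@@H]2c3c(cc(OC)c(OCc4ccccc4)c3OC)C[C@H](C(O)CO)[C@H]2COS(=O)(=O)O)cc(OC)c1OCc1ccccc1 | intermediate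
24 | [(1R,2S,3S)-7-(benzyloxy)-1-[4-(benzyloxy)-3,5-dimethoxyphenyl]-3-formyl-6,8-dimethoxy-1,2,3,4-tetrahydronaphthalen-2-yl]methyl hydrogen sulfate | COc1cc([C@@H]2c3c(cc(OC)c(OCc4ccccc4)c3OC)C[C@H](C=O)[C@H]2COS(=O)(=O)O)cc(OC)c1OCc1ccccc1 | intermediate
25 | [(1R,2S,3S)-7-(benzyloxy)-1-[4-(benzyloxy)-3,5-dimethoxyphenyl]-3-(hydroxymethyl)-6,8-dimethoxy-1,2,3,4-tetrahydronaphthalen-2-yl]methyl hydrogen sulfate | COc1cc([C@@H]2c3c(cc(OC)c(OCc4ccccc4)c3OC)C[C@H](CO)[C@H]2COS(=O)(=O)O)cc(OC)c1OCc1ccccc1 | intermediate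
26 | [(1R,2S,3S)-7-hydroxy-1-(4-hydroxy-3,5-dimethoxyphenyl)-3-(hydroxymethyl)-6,8-dimethoxy-1,2,3,4-tetrahydronaphthalen-2-yl]methyl hydrogen sulfate | COc1cc([C@@H]2c3c(cc(OC)c(O)c3OC)C[C@H](CO)[C@H]2COS(=O)(=O)O)cc(OC)c1O | target

**Step count**

Total steps: 15. Longest linear sequence: 13 (steps 1–4 and 7–15 from syringaldehyde); the boronic acid branch (steps 5–6) joins at step 7.

**Steps most likely to fail**

Step 10. The closure may show poor facial selectivity at C3, because the peri methoxy group on C8 pushes the C1 aryl group toward the pseudo-axial site, which would favour the 1,3-trans product. The arylpalladium intermediate may also be diverted into C–H arylation of the pendant ring. The fallback sets out from 16 and comes back at 18, forming the same two bonds in separate operations with C3 under pure catalyst control. Stille coupling of 16 with allyltributylstannane (Pd(PPh3)4, LiCl, dioxane, 100 °C) would give the ortho-allyl malonate dimethyl 2-[(R)-[3-(benzyloxy)-2,4-dimethoxy-6-(prop-2-en-1-yl)phenyl][4-(benzyloxy)-3,5-dimethoxyphenyl]methyl]propanedioate F1 (C4–C4a bond). Cross-metathesis with (Z)-but-2-ene-1,4-diyl dimethyl dicarbonate (second-generation Hoveyda–Grubbs catalyst, CH2Cl2, 40 °C) would give the (E)-allylic methyl carbonate F2. Iridium-catalysed intramolecular allylic alkylation ([Ir(cod)Cl]2, a Feringa-type phosphoramidite in the hand that delivers the (R) centre, TBD, THF, rt) would then close C2–C3 at the inner allyl carbon, where the ligand fixes the face of ionisation, and give 18.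

Step 7. Aryl transfer to the peri-hindered C4 of 8 may be slow, protodeboronation of 13 may outrun it, the β-dicarbonyl enolate may hold back the rhodium, or the face selectivity may erode on this trisubstituted acceptor. The fallback sets out from 5 and from aryllithium 11 (made from 10 as in step 6) and comes back at 15. Addition of 11 (2.2 equiv, THF, −78 to 0 °C) to 5 would give the racemic benzhydrol 4-(benzyloxy)-2-[[4-(benzyloxy)-3,5-dimethoxyphenyl](hydroxy)methyl]-3,5-dimethoxyphenol F3. Sodium 4-methylbenzenesulfinate in aqueous formic acid would convert it into the sulfone 4-(benzyloxy)-2-[[4-(benzyloxy)-3,5-dimethoxyphenyl](4-methylbenzenesulfonyl)methyl]-3,5-dimethoxyphenol F4. Aqueous K2CO3 with a cinchona-derived bifunctional squaramide in toluene would release the ortho-quinone methide F5, to which dimethyl malonate 6 adds under catalyst control (asymmetric Michael addition) to give 15. Any 14 formed by lactonisation is opened as in step 8.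

Step 14. The oxidant may attack the electron-rich rings, the α-branched aldehyde may epimerise at C3 before reduction, and material may be lost in separating the ionic sulfate from inorganic salts. The fallback sets out from 21 and comes back at 26, keeping all intermediates neutral until the penultimate stage.
- TBDPSCl and imidazole (DMF) would give the C2a silyl ether F6.
- The same OsO4/NaIO4/2,6-lutidine cleavage would pass through glycol F7 and aldehyde F8, and NaBH4 would give the C3a alcohol F9.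
- NaH and BnBr (DMF, 0 °C) would give the C3a benzyl ether F10.
- TBAF (THF) would free the C2a alcohol F11.
- SO3·pyridine would give the tribenzyl sulfate F12.
- Hydrogenolysis over Pd/C (H2, MeOH) would remove all three benzyl groups and give 26.

**Further compounds**

F1 | step 10 | dimethyl 2-[(R)-[3-(benzyloxy)-2,4-dimethoxy-6-(prop-2-en-1-yl)phenyl][4-(benzyloxy)-3,5-dimethoxyphenyl]methyl]propanedioate | COc1cc([C@@H](C(C(=O)OC)C(=O)OC)c2c(OC)c(OCc3ccccc3)c(OC)cc2CC=C)cc(OC)c1OCc1ccccc1
F2 | step 10 | dimethyl 2-[(R)-[3-(benzyloxy)-2,4-dimethoxy-6-[(2E)-4-(methoxycarbonyloxy)but-2-en-1-yl]phenyl][4-(benzyloxy)-3,5-dimethoxyphenyl]methyl]propanedioate | COc1cc([C@@H](C(C(=O)OC)C(=O)OC)c2c(OC)c(OCc3ccccc3)c(OC)cc2C/C=C/COC(=O)OC)cc(OC)c1OCc1ccccc1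
F3 | step 7 | 4-(benzyloxy)-2-[[4-(benzyloxy)-3,5-dimethoxyphenyl](hydroxy)methyl]-3,5-dimethoxyphenol (racemic) | COc1cc(C(O)c2c(OC)c(OCc3ccccc3)c(OC)cc2O)cc(OC)c1OCc1ccccc1
F4 | step 7 | 4-(benzyloxy)-2-[[4-(benzyloxy)-3,5-dimethoxyphenyl](4-methylbenzenesulfonyl)methyl]-3,5-dimethoxyphenol (racemic) | COc1cc(C(c2c(OC)c(OCc3ccccc3)c(OC)cc2O)S(=O)(=O)c2ccc(C)cc2)cc(OC)c1OCc1ccccc1
F5 | step 7 | 4-(benzyloxy)-6-[[4-(benzyloxy)-3,5-dimethoxyphenyl]methylidene]-3,5-dimethoxycyclohexa-2,4-dien-1-one (ortho-quinone methide) | COC1=CC(=O)C(=Cc2cc(OC)c(OCc3ccccc3)c(OC)c2)C(OC)=C1OCc1ccccc1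
F6 | step 14 | C2a-O-tert-butyldiphenylsilyl ether of 21 | COc1cc([C@@H]2c3c(cc(OC)c(OCc4ccccc4)c3OC)C[C@H](C=C)[C@H]2CO[Si](c5ccccc5)(c6ccccc6)C(C)(C)C)cc(OC)c1OCc1ccccc1
F7 | step 14 | C3 1,2-dihydroxyethyl glycol from F6, carbinol epimers | COc1cc([C@@H]2c3c(cc(OC)c(OCc4ccccc4)c3OC)C[C@H](C(O)CO)[C@H]2CO[Si](c5ccccc5)(c6ccccc6)C(C)(C)C)cc(OC)c1OCc1ccccc1
F8 | step 14 | C3 aldehyde with C2a-O-tert-butyldiphenylsilyl ether | COc1cc([C@@H]2c3c(cc(OC)c(OCc4ccccc4)c3OC)C[C@H](C=O)[C@H]2CO[Si](c5ccccc5)(c6ccccc6)C(C)(C)C)cc(OC)c1OCc1ccccc1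
F9 | step 14 | C3a alcohol with C2a-O-tert-butyldiphenylsilyl ether | COc1cc([C@@H]2c3c(cc(OC)c(OCc4ccccc4)c3OC)C[C@H](CO)[C@H]2CO[Si](c5ccccc5)(c6ccccc6)C(C)(C)C)cc(OC)c1OCc1ccccc1
F10 | step 14 | C3a benzyl ether with C2a-O-tert-butyldiphenylsilyl ether | COc1cc([C@@H]2c3c(cc(OC)c(OCc4ccccc4)c3OC)C[C@H](COCc5ccccc5)[C@H]2CO[Si](c6ccccc6)(c7ccccc7)C(C)(C)C)cc(OC)c1OCc1ccccc1
F11 | step 14 | C2a alcohol with C3a benzyl ether | COc1cc([C@@H]2c3c(cc(OC)c(OCc4ccccc4)c3OC)C[C@H](COCc5ccccc5)[C@H]2CO)cc(OC)c1OCc1ccccc1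
F12 | step 14 | C2a hydrogen sulfate with C3a benzyl ether (tribenzyl target) | COc1cc([C@@H]2c3c(cc(OC)c(OCc4ccccc4)c3OC)C[C@H](COCc5ccccc5)[C@H]2COS(=O)(=O)O)cc(OC)c1OCc1ccccc1
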